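**Retrosynthetic overview**

1. Ring numbering: C1 and C4 carry OH, C6 carries CH3, C2 carries the side chain C1'–C16'. The strategy rests on the E-trisubstituted allylarene unit ring C2–C1'H2–C2'H=C3'(CH3)–C4'. The arene is the only ring and is bought, so no ring is formed.
2. The hydroquinone comes from its dimethyl ether 21 by oxidation to the quinone and reduction. The (E)-C9'=C10' alkene comes from a C9'≡C10' alkyne by hydroxyl-directed trans reduction.
3. C8'–C9' is cut to allylic bromide 15 and (S)-alkynol 19. C11' is set by asymmetric epoxidation of geraniol and carried through an epoxy chloride fragmentation.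
4. C3'–CH3 and C1'–C2' are cut to alkyne 6, Al(CH3)3 and benzylic chloride 11 (methylalumination, then nickel-catalysed coupling in the same flask).
5. Alkyne 6 comes from pent-4-yn-1-ol (the Wittig step sets C6'=C7'). Chloride 11 comes from 4-methoxy-2-methylphenol by ortho-formylation.

Key step: step 8

Assumption: in step 16 both quinone oxygens are taken to come from water (aryl–oxygen cleavage with loss of two molecules of methanol), as is usual for cerium oxidations of hydroquinone dimethyl ethers.

**Route**

Step 1
Reactants: 1 pent-4-yn-1-ol; 2 ethyl 2-(triphenylphosphoranylidene)propanoate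
Product: 4 ethyl (2E)-2-methylhept-2-en-6-ynoate, via pent-4-ynal 3 (not isolated)
Conditions: TEMPO (10 mol %), PhI(OAc)2 (1.1 equiv), CH2Cl2, rt; then 2 (1.3 equiv), rt
Reagents that add atoms: none
Why: Nitroxyl-catalysed oxidation gives the volatile aldehyde, which is trapped in the same flask by Wittig olefination; the stabilised α-methyl ylide should give the E-enoate.

Step 2
Reactants: 4 ethyl (2E)-2-methylhept-2-en-6-ynoate
Product: 5 (2E)-2-methylhept-2-en-6-yn-1-ol
Conditions: (i-Bu)2AlH (2.2 equiv), CH2Cl2, −78 °C; aq. KNaC4H4O6 work-up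
Reagents that add atoms: none
Why: Aluminium hydride 1,2-reduction of an enoate to the allylic alcohol; at −78 °C the terminal alkyne and the alkene geometry should be unaffected.

Step 3
Reactants: 5 (2E)-2-methylhept-2-en-6-yn-1-ol
Product: 6 tert-butyldimethyl{[(2E)-2-methylhept-2-en-6-yn-1-yl]oxy}silane
Conditions: TBSCl, imidazole, CH2Cl2, rt
Reagents that add atoms: tert-butyldimethylsilyl chloride, CC(C)(C)[Si](C)(C)Cl
Why: Standard silylation of a primary alcohol; the silyl ether masks the hydroxyl toward Al(CH3)3 in step 8.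

Step 4
Reactants: 7 4-methoxy-2-methylphenol
Product: 8 2-hydroxy-5-methoxy-3-methylbenzaldehyde
Conditions: MgCl2 (1.5 equiv), Et3N (3.75 equiv), (CH2O)n, MeCN, reflux; aq. HCl work-up
Reagents that add atoms: paraformaldehyde (as formaldehyde), C=O
Why: Casnati–Skattebøl ortho-formylation: the magnesium phenoxide directs formaldehyde to the only free ortho position, and a second formaldehyde oxidises the benzylic alkoxide to the aldehyde.

Step 5
Reactants: 8 2-hydroxy-5-methoxy-3-methylbenzaldehyde
Product: 9 2,5-dimethoxy-3-methylbenzaldehyde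
Conditions: CH3I, K2CO3, DMF, rt
Reagents that add atoms: iodomethane, CI
Why: Williamson O-methylation of the phenoxide.

Step 6
Reactants: 9 2,5-dimethoxy-3-methylbenzaldehyde
Product: 10 (2,5-dimethoxy-3-methylphenyl)methanol
Conditions: NaBH4, MeOH, 0 °C
Reagents that add atoms: none
Why: Borohydride reduction of an aryl aldehyde to the benzylic alcohol.

Step 7
Reactants: 10 (2,5-dimethoxy-3-methylphenyl)methanol
Product: 11 1-(chloromethyl)-2,5-dimethoxy-3-methylbenzene
Conditions: SOCl2 (1.2 equiv), DMF (cat.), CH2Cl2, 0 °C → rt; used without chromatography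
Reagents that add atoms: thionyl chloride, O=S(Cl)Cl
Why: Deoxychlorination of an electron-rich benzylic alcohol via its chlorosulfite; the product is taken on crude because such chlorides solvolyse on silica.

Step 8
Reactants: 6 tert-butyldimethyl{[(2E)-2-methylhept-2-en-6-yn-1-yl]oxy}silane; 11 1-(chloromethyl)-2,5-dimethoxy-3-methylbenzene
Product: 13 tert-butyl{[(2E,6E)-8-(2,5-dimethoxy-3-methylphenyl)-2,6-dimethylocta-2,6-dien-1-yl]oxy}dimethylsilane, via (E)-alkenyldimethylalane 12 (not isolated)
Conditions: Al(CH3)3 (2.0 equiv), Cp2ZrCl2 (0.25 equiv), ClCH2CH2Cl, 0 °C → rt; volatiles removed in vacuo, residue taken up in THF; then 11 (0.9 equiv), NiCl2(PPh3)2 (5 mol %) pre-reduced with n-BuLi (10 mol %), THF, 0 °C → rt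
Reagents that add atoms: trimethylaluminium, C[Al](C)C
Why: Negishi carboalumination followed by nickel-catalysed alkenyl–benzyl cross-coupling: Cp2ZrCl2 and Al(CH3)3 form a cationic methylzirconocene that adds methyl and metal syn across the terminal alkyne of 6, methyl going to the internal carbon (C3') and the metal to the terminal carbon (C2'), and transmetalation gives the (E)-alkenyldimethylalane 12. Zerovalent nickel, made from NiCl2(PPh3)2 and n-BuLi, inserts into the benzylic C–Cl bond of 11, accepts the alkenyl group from aluminium and forms C1'–C2' by reductive elimination with retention of alkene geometry. The closest known reaction type is the zirconium-catalysed methylalumination of terminal alkynes combined with nickel-catalysed coupling of alkenylalanes with benzylic chlorides. No ring is closed and no stereocentre is formed; the only stereochemical element created is the E geometry of C2'=C3'. The step needs regioselective, syn carbometalation and a stereoretentive coupling, which the terminal alkyne and the configurationally stable sp2 C–Al bond provide, while bond formation at a benzylic carbon excludes the SN2' and E/Z scrambling open to an allylic electrophile. The C6'=C7' alkene, the silyl ether and the aryl methyl ethers should not react with Al(CH3)3 under these conditions.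

Step 9
Reactants: 13 tert-butyl{[(2E,6E)-8-(2,5-dimethoxy-3-methylphenyl)-2,6-dimethylocta-2,6-dien-1-yl]oxy}dimethylsilane
Product: 14 (2E,6E)-8-(2,5-dimethoxy-3-methylphenyl)-2,6-dimethylocta-2,6-dien-1-ol
Conditions: Bu4NF, THF, 0 °C → rt
Reagents that add atoms: none
Why: Fluoride-induced desilylation of a primary silyl ether; nothing else in the molecule is fluoride-labile.

Step 10
Reactants: 14 (2E,6E)-8-(2,5-dimethoxy-3-methylphenyl)-2,6-dimethylocta-2,6-dien-1-ol
Product: 15 1-[(2E,6E)-8-bromo-3,7-dimethylocta-2,6-dien-1-yl]-2,5-dimethoxy-3-methylbenzene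
Conditions: CBr4, PPh3, CH2Cl2, 0 °C; filtered through a short pad and used at once
Reagents that add atoms: carbon tetrabromide, BrC(Br)(Br)Br
Why: Appel bromination of a primary allylic alcohol under neutral conditions, which should proceed by SN2 at C8' without allylic transposition or loss of the C6'=C7' geometry.

Step 11
Reactants: 16 geraniol
Product: 17 [(2S,3S)-3-methyl-3-(4-methylpent-3-en-1-yl)oxiran-2-yl]methanol ((2S,3S)-2,3-epoxygeraniol)
Conditions: Ti(O-i-Pr)4 (5 mol %), L-(+)-diethyl tartrate (7.5 mol %), t-BuOOH (1.5 equiv), 4 Å molecular sieves, CH2Cl2, −20 °C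
Reagents that add atoms: tert-butyl hydroperoxide, CC(C)(C)OO
Why: Katsuki–Sharpless asymmetric epoxidation: the titanium–L-tartrate complex delivers oxygen to one face of the allylic alcohol alkene only, which sets C3 (the later C11') as S, and the remote trisubstituted alkene lacks the directing hydroxyl and should not react.

Step 12
Reactants: 17 [(2S,3S)-3-methyl-3-(4-methylpent-3-en-1-yl)oxiran-2-yl]methanol
Product: 18 (2R,3S)-2-(chloromethyl)-3-methyl-3-(4-methylpent-3-en-1-yl)oxirane
Conditions: PPh3, CCl4, NaHCO3 (cat.), reflux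
Reagents that add atoms: tetrachloromethane, ClC(Cl)(Cl)Cl
Why: Appel chlorination of the primary alcohol with bicarbonate buffering, which leaves the epoxide closed; the descriptor at C2 changes only because of the priority of chlorine.

Step 13
Reactants: 18 (2R,3S)-2-(chloromethyl)-3-methyl-3-(4-methylpent-3-en-1-yl)oxirane
Product: 19 (3S)-3,7-dimethyloct-6-en-1-yn-3-ol
Conditions: n-BuLi (3.3 equiv), THF, −40 °C → −20 °C; then H2O
Reagents that add atoms: none
Why: Base-induced double elimination of a 2,3-epoxy chloride: deprotonation next to chlorine opens the epoxide to a chlorovinyl alkoxide, loss of HCl gives the acetylide, and the C3–O bond is never broken, so the S configuration is retained.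

Step 14
Reactants: 15 1-[(2E,6E)-8-bromo-3,7-dimethylocta-2,6-dien-1-yl]-2,5-dimethoxy-3-methylbenzene; 19 (3S)-3,7-dimethyloct-6-en-1-yn-3-ol
Product: 20 (6S,10E,14E)-16-(2,5-dimethoxy-3-methylphenyl)-2,6,10,14-tetramethylhexadeca-2,10,14-trien-7-yn-6-ol
Conditions: CuI (1.0 equiv), NaI (1.0 equiv), K2CO3 (1.5 equiv), DMF, rt
Reagents that add atoms: none
Why: Copper-mediated alkynylation of a primary allylic halide: the copper acetylide formed with carbonate displaces the allylic halide at the primary carbon C8' to give the skipped enyne, and the tertiary hydroxyl is not alkylated by carbonate.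

Step 15
Reactants: 20 (6S,10E,14E)-16-(2,5-dimethoxy-3-methylphenyl)-2,6,10,14-tetramethylhexadeca-2,10,14-trien-7-yn-6-ol
Product: 21 (6S,7E,10E,14E)-16-(2,5-dimethoxy-3-methylphenyl)-2,6,10,14-tetramethylhexadeca-2,7,10,14-tetraen-6-ol
Conditions: NaAlH2(OCH2CH2OCH3)2 (3 equiv), THF, 0 °C → rt; aq. KNaC4H4O6 work-up
Reagents that add atoms: none
Why: Hydroxyl-directed trans-hydroalumination of a propargylic alcohol: the aluminium alkoxide delivers hydride across the triple bond in anti fashion and protonolysis of the C–Al bond gives the E-alkene, while isolated alkenes, aryl ethers and the carbinol stereocentre are untouched.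

Step 16
Reactants: 21 (6S,7E,10E,14E)-16-(2,5-dimethoxy-3-methylphenyl)-2,6,10,14-tetramethylhexadeca-2,7,10,14-tetraen-6-ol
Product: 22 2-[(2E,6E,9E,11S)-11-hydroxy-3,7,11,15-tetramethylhexadeca-2,6,9,14-tetraen-1-yl]-6-methylcyclohexa-2,5-diene-1,4-dione
Conditions: (NH4)2Ce(NO3)6 (2.5 equiv), MeCN/H2O, 0 °C, short contact time
Reagents that add atoms: water, O
Why: Oxidative demethylation of a hydroquinone dimethyl ether by tetravalent cerium: two one-electron oxidations with attack of water at the methoxy-bearing carbons release methanol and give the para-quinone, and the brief exposure at 0 °C should spare the tertiary allylic alcohol and the alkenes.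

Step 17
Reactants: 22 2-[(2E,6E,9E,11S)-11-hydroxy-3,7,11,15-tetramethylhexadeca-2,6,9,14-tetraen-1-yl]-6-methylcyclohexa-2,5-diene-1,4-dione
Product: 23 2-[(2E,6E,9E,11S)-11-hydroxy-3,7,11,15-tetramethylhexadeca-2,6,9,14-tetraen-1-yl]-6-methylbenzene-1,4-diol (target)
Conditions: Na2S2O4, Et2O/H2O, rt, under argon
Reagents that add atoms: none
Why: Dithionite reduction of a para-benzoquinone to the hydroquinone under neutral two-phase conditions, which leaves the alkenes and the tertiary allylic alcohol intact.

**Compound list**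

1 | pent-4-yn-1-ol | C#CCCCO | starting material
2 | ethyl 2-(triphenylphosphoranylidene)propanoate | CCOC(=O)C(C)=P(c1ccccc1)(c1ccccc1)c1ccccc1 | starting material
3 | pent-4-ynal | C#CCCC=O | intermediate
4 | ethyl (2E)-2-methylhept-2-en-6-ynoate | C#CCC/C=C(\C)C(=O)OCC | intermediate
5 | (2E)-2-methylhept-2-en-6-yn-1-ol | C#CCC/C=C(\C)CO | intermediate
6 | tert-butyldimethyl{[(2E)-2-methylhept-2-en-6-yn-1-yl]oxy}silane | C#CCC/C=C(\C)CO[Si](C)(C)C(C)(C)C | intermediate
7 | 4-methoxy-2-methylphenol | COc1ccc(O)c(C)c1 | starting material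
8 | 2-hydroxy-5-methoxy-3-methylbenzaldehyde | COc1cc(C)c(O)c(C=O)c1 | intermediate
9 | 2,5-dimethoxy-3-methylbenzaldehyde | COc1cc(C)c(OC)c(C=O)c1 | intermediate
10 | (2,5-dimethoxy-3-methylphenyl)methanol | COc1cc(C)c(OC)c(CO)c1 | intermediate
11 | 1-(chloromethyl)-2,5-dimethoxy-3-methylbenzene | COc1cc(C)c(OC)c(CCl)c1 | intermediate
12 | {(1E,5E)-7-[(tert-butyldimethylsilyl)oxy]-2,6-dimethylhepta-1,5-dien-1-yl}dimethylalane | C[Al](C)/C=C(\C)CC/C=C(\C)CO[Si](C)(C)C(C)(C)C | intermediate
13 | tert-butyl{[(2E,6E)-8-(2,5-dimethoxy-3-methylphenyl)-2,6-dimethylocta-2,6-dien-1-yl]oxy}dimethylsilane | COc1cc(C)c(OC)c(C/C=C(\C)CC/C=C(\C)CO[Si](C)(C)C(C)(C)C)c1 | intermediate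
14 | (2E,6E)-8-(2,5-dimethoxy-3-methylphenyl)-2,6-dimethylocta-2,6-dien-1-ol | COc1cc(C)c(OC)c(C/C=C(\C)CC/C=C(\C)CO)c1 | intermediate
15 | 1-[(2E,6E)-8-bromo-3,7-dimethylocta-2,6-dien-1-yl]-2,5-dimethoxy-3-methylbenzene | COc1cc(C)c(OC)c(C/C=C(\C)CC/C=C(\C)CBr)c1 | intermediate
16 | geraniol, (2E)-3,7-dimethylocta-2,6-dien-1-ol | CC(C)=CCC/C(C)=C/CO | starting material
17 | [(2S,3S)-3-methyl-3-(4-methylpent-3-en-1-yl)oxiran-2-yl]methanol | OC[C@@H]1O[C@@]1(C)CCC=C(C)C | intermediate
18 | (2R,3S)-2-(chloromethyl)-3-methyl-3-(4-methylpent-3-en-1-yl)oxirane | ClC[C@@H]1O[C@@]1(C)CCC=C(C)C | intermediate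
19 | (3S)-3,7-dimethyloct-6-en-1-yn-3-ol | CC(C)=CCC[C@](C)(O)C#C | intermediate
20 | (6S,10E,14E)-16-(2,5-dimethoxy-3-methylphenyl)-2,6,10,14-tetramethylhexadeca-2,10,14-trien-7-yn-6-ol | COc1cc(C)c(OC)c(C/C=C(\C)CC/C=C(\C)CC#C[C@@](C)(O)CCC=C(C)C)c1 | intermediate
21 | (6S,7E,10E,14E)-16-(2,5-dimethoxy-3-methylphenyl)-2,6,10,14-tetramethylhexadeca-2,7,10,14-tetraen-6-ol | COc1cc(C)c(OC)c(C/C=C(\C)CC/C=C(\C)C/C=C/[C@@](C)(O)CCC=C(C)C)c1 | intermediate
22 | 2-[(2E,6E,9E,11S)-11-hydroxy-3,7,11,15-tetramethylhexadeca-2,6,9,14-tetraen-1-yl]-6-methylcyclohexa-2,5-diene-1,4-dione | CC1=CC(=O)C=C(C/C=C(\C)CC/C=C(\C)C/C=C/[C@@](C)(O)CCC=C(C)C)C1=O | intermediate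
23 | 2-[(2E,6E,9E,11S)-11-hydroxy-3,7,11,15-tetramethylhexadeca-2,6,9,14-tetraen-1-yl]-6-methylbenzene-1,4-diol | Cc1cc(O)cc(C/C=C(\C)CC/C=C(\C)C/C=C/[C@@](C)(O)CCC=C(C)C)c1O | target

**Step count**

Total: 17 steps. Longest linear sequence: 11 steps (4, 5, 6, 7, 8, 9, 10, 14, 15, 16, 17, from 4-methoxy-2-methylphenol).

**Steps most likely to fail and fallbacks**

Step 8. The carbometalation may stall or give some of the regioisomeric alane. The alane may be protonated before coupling. The benzylic chloride may homocouple or take up a methyl group from residual Al(CH3)3.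
Fallback: setting out from 6 and 11, the polarity of the coupling is reversed and the alkenyl partner is isolated. The methylalumination of 6 is run as before and the alane 12 is quenched with I2 in THF at −30 °C, which should give tert-butyl{[(2E,6E)-7-iodo-2,6-dimethylhepta-2,6-dien-1-yl]oxy}dimethylsilane F1, purified free of regioisomer. Separately, 11 is treated with Zn and LiCl in THF to give (2,5-dimethoxy-3-methylbenzyl)zinc chloride F2. Negishi coupling of F1 with F2 under Pd(PPh3)4 (zerovalent palladium) in THF should give 13, where the route is rejoined.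

Step 14. The copper acetylide may attack the allylic system at C6' (SN2' pathway) and give a branched enyne. The allylic halide may isomerise at C6'=C7' or decompose before the hindered tertiary alkynol couples.
Fallback: setting out from 19, the alkyne is reduced to an E-alkenyl metal before the C8'–C9' bond is made. Palladium-catalysed hydrostannation of 19 (Bu3SnH, PdCl2(PPh3)2, THF) should give (1E,3S)-3,7-dimethyl-1-(tributylstannyl)octa-1,6-dien-3-ol F3, the hindered carbinol directing tin to the terminal carbon. Stille coupling of F3 with bromide 15 (Pd2(dba)3, AsPh3, THF, rt to 50 °C) joins the alkenyl group to the less substituted allyl terminus and should give 21 directly, where the route is rejoined; compound 20 and step 15 are bypassed.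

Step 16. The acidic cerium medium may ionise the tertiary allylic alcohol, leading to allylic transposition, elimination or cyclisation onto the neighbouring alkenes, and the electron-rich alkenes may be over-oxidised.
Fallback: setting out from 20, the oxidation is moved ahead of the alkyne reduction, so that the carbinol is still propargylic and far less prone to ionisation. Treatment of 20 with (NH4)2Ce(NO3)6 in MeCN/H2O at 0 °C should give 2-[(2E,6E,11S)-11-hydroxy-3,7,11,15-tetramethylhexadeca-2,6,14-trien-9-yn-1-yl]-6-methylcyclohexa-2,5-diene-1,4-dione F4. Reduction with Na2S2O4 in Et2O/H2O should give 2-[(2E,6E,11S)-11-hydroxy-3,7,11,15-tetramethylhexadeca-2,6,14-trien-9-yn-1-yl]-6-methylbenzene-1,4-diol F5. Excess NaAlH2(OCH2CH2OCH3)2 in THF under argon, with the phenols carried as inert aluminium aryloxides, should then effect the trans reduction and give the target 23 directly.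

**Further compounds**

F1 | step 8 | tert-butyl{[(2E,6E)-7-iodo-2,6-dimethylhepta-2,6-dien-1-yl]oxy}dimethylsilane | I/C=C(\C)CC/C=C(\C)CO[Si](C)(C)C(C)(C)C
F2 | step 8 | (2,5-dimethoxy-3-methylbenzyl)zinc chloride | COc1cc(C)c(OC)c(C[Zn]Cl)c1
F3 | step 14 | (1E,3S)-3,7-dimethyl-1-(tributylstannyl)octa-1,6-dien-3-ol | CCCC[Sn](CCCC)(CCCC)/C=C/[C@@](C)(O)CCC=C(C)C
F4 | step 16 | 2-[(2E,6E,11S)-11-hydroxy-3,7,11,15-tetramethylhexadeca-2,6,14-trien-9-yn-1-yl]-6-methylcyclohexa-2,5-diene-1,4-dione | CC1=CC(=O)C=C(C/C=C(\C)CC/C=C(\C)CC#C[C@@](C)(O)CCC=C(C)C)C1=O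
F5 | step 16 | 2-[(2E,6E,11S)-11-hydroxy-3,7,11,15-tetramethylhexadeca-2,6,14-trien-9-yn-1-yl]-6-methylbenzene-1,4-diol | Cc1cc(O)cc(C/C=C(\C)CC/C=C(\C)CC#C[C@@](C)(O)CCC=C(C)C)c1O
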